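## Structural features

The target is a bicyclo[3.3.1]nonan-9-one: ring A (C1–C2–C3–C4–C5–C9) and ring B (C1–C8–C7–C6–C5–C9) share the bridgeheads C1 and C5 and the carbonyl carbon C9, and C3 carries the nitrogen of an (E)-7-oxododec-2-enamide. Seven stereocentres are contiguous: C1 (H), C2 (OH), C3 (N), C5 (tertiary OH), the C6–C7 epoxide and C8 (OH). Read on a chair–chair model, every non-bridgehead heteroatom is exo, that is, on the side of its ring turned towards C9. The C2 and C8 hydroxyls are axial and syn to the C9 carbonyl, the C3 nitrogen is equatorial and cis to the C2 hydroxyl, and the epoxide is syn to the C8 hydroxyl. The core is fragile towards base, because C2 and C8 are both aldol carbinols of the C9 ketone through C1, C5 is an α-ketol and the C8-hydroxy epoxide can be opened; the side chain holds an enolisable ketone and an enamide and must arrive last. The difficulty is twofold: C5 is a quaternary bridgehead carbinol that must be set in absolute terms, and the exo face is also the face that reagents attack, so hydride places oxygen endo and each exo oxygen must come from a suprafacial oxygen transfer or an inversion. The key step exploits the fact that C5 and C1 are the two α-carbons of the C9 ketone and C2, the first carbon of the bridge C2–C3–C4 that joins them, is a β-carbinol: ring A is the imprint of an enal laid across the α,α′-positions of the ring-B cyclohexanone.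

## Logic of the disconnections

**34 to 25 and 31.** The amide N–C(O) bond is cut first. The enoyl ketone chain would not survive enolate chemistry, silyl triflate or allylic oxidation, and removing it leaves a core whose nitrogen is masked as an azide. The forward step must acylate nitrogen in the presence of three free hydroxyls and without base.

**31 to 29 and 30.** The C2′=C3′ alkene is cut by cross-metathesis logic into a terminal alkene and acrylic acid. The forward step must favour cross- over homo-coupling and give the E alkene.

**29 to 26 and 27.** The C6′–C7′ bond next to the ketone is cut into a pentyl nucleophile and a nitrile carbon, both commercial. The forward addition must stop at the ketone oxidation level.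

**25 to 24.** The two epoxide C–O bonds at C6 and C7 are removed to leave the C6=C7 alkene. The forward step must deliver oxygen to the exo face, syn to the C8 hydroxyl, which can direct it.

**24 to 22.** The C8–O bond is cut back to the allylic methylene; C8 is the only allylic C–H position because C5 is quaternary. The forward oxidation must be suprafacial on the exo face and must return the alkene to C6=C7.

**22 to 18.** The C5–O bond is exchanged for a C5–carboxyl bond. The carboxyl is the activating group needed to build C5, and a bridgehead radical can only accept oxygen with retention. The forward step must produce that radical in the presence of an alkene and an azide.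

**18 to 16.** The C2 O–Si bond and the carboxyl O–H are traced back to a free hydroxyl and a tert-butyl ester. One silyl triflate operation must do both without generating alkoxide.

**16 to 13 to 12.** The C2–O bond of the exo alcohol is cut with inversion, then the C2–H bond of the endo alcohol is cut back to the ketone. Hydride will enter C2 from the exo face, anti to the axial C1–C8 bond, so direct reduction can only give the endo alcohol. The exo oxygen therefore demands a clean SN2 displacement on an equatorial sulfonate, and the reduction must select C2 over C9.

**12 to 9.** The C3–N bond is cut to an enolate and an electrophilic azide. C3 is the only enolisable position of the dione, and the exo face is open. The forward step must transfer azide and not a diazo group.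

**9 to 8.** The C2 carbonyl is returned to the carbinol produced by the annulation. This removes any need to control C2 in the ring-forming step.

**8 to 5 and 6.** The C4–C5 and C1–C2 bonds are cut, removing ring A and three stereocentres and leaving a cyclohexenone β-keto ester and acrolein. The forward step must set the quaternary C5 enantioselectively and then close the aldol at C1.

**5 to 4 to 2 to 1.** The C9 ketone is unmasked from a methyl enol ether, the 1,4-diene comes from the arene by dissolving-metal reduction, and the tert-butyl ester comes from the acid. The forward steps must keep the C6=C7 alkene out of conjugation and keep the ester intact.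

## Other disconnections considered

**Alternative 1:** The cut is the C3–N bond, made last on a core that already holds every oxygen. In the forward step the C2-exo primary carbamate A1 (C5 triethylsilyl ether, C8 tert-butyldimethylsilyl ether, epoxide in place) is oxidised by PhI(OAc)2 with Rh2(esp)2 and MgO. The rhodium nitrene inserts into the exo C3–H bond with retention and gives the cis-fused oxazolidinone A2.
- In favour: the tether guarantees the cis C2–O/C3–N relationship and C3 needs no carbonyl activation. The oxidation, azidation, reduction and inversion of steps 5 to 8 would disappear, and on this point the alternative is better than the chosen plan.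
- Against: C3–H is an unactivated methylene, so the insertion is the least favourable class for carbamate nitrenes. A1 requires a C2-exo alcohol of defined configuration, which the chosen annulation does not have to deliver. The cyclic carbamate must then be opened on a molecule holding an epoxide, an α-ketol and two retro-aldol sites, before two silyl ethers are removed and the amine is acylated.
- Comparison: it builds no ring, so it is the equal of the chosen plan only once a core synthesis is added. It is mechanistically cleaner at C2/C3 and worse in the endgame, where the chosen plan needs one base-free step after unmasking nitrogen.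

**Alternative 2:** The cut is C1–C2 and C1–C8, two aldol bonds to one carbon. In the forward step the acyclic keto dialdehyde A3 is enolised at its methyl group by MgBr2·OEt2 and a tertiary amine. The first aldol closes ring A, the new ring ketone enolises again towards the same carbon, and the second aldol closes ring B to give the meso dienediol A4.
- In favour: two rings and two C–C bonds form in one step from an achiral chain, which is better than the chosen key step (one ring). Magnesium chelation between the enolate oxygen and each aldehyde oxygen should place both hydroxyls syn to C9, the exo configuration that the chosen plan reaches only by inversion at C2 and by selenium chemistry at C8; on this point it is also better.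
- Against: A3 holds a tertiary hydroxyl cis-disposed to two enals, so lactol formation and Z to E isomerisation threaten it before enolisation. A4 is meso, so absolute configuration must come from a later enantiotopic differentiation of two alkenes. The ring-A alkene then needs a net hydroamination with nitrogen exo at C3 and hydrogen at C4, for which no direct method fits.
- Comparison: it is shorter to the carbon skeleton and equal in the ease of the ring-B epoxidation. It is weaker in precursor stability, in the timing of enantiocontrol (the chosen plan sets it at the first C–C bond) and in the nitrogen introduction, so the total count is unlikely to be lower.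

**Alternative 3:** The cut is C5–C6 and C1–C8, with ring B laid on from a malonyl unit. In the forward step the enantiopure silyl enol ether A5 (C2 silyl ether, C3 dibenzylamine, C5 silyl ether) is C-acylated at C1 by malonyl dichloride A6. The remaining acid chloride then acylates C5 through the C9 enol to give the trione A7.
- In favour: nitrogen and the C2 oxygen arrive with ring A in their final cis-exo arrangement and can come from the chiral pool, which is better than the chosen plan on that point. The key step forms two C–C bonds and one ring, which is equal.
- Against: the second acylation must create a quaternary centre at an α-silyloxy carbon through a hindered tetrasubstituted enol, and O-acylation to an enol lactone is the usual competing path. Ring B arrives one oxidation level too high at both C6 and C8. The two carbonyls must then be told apart, C8 reduced from the hindered endo face, C6 turned into the alkene and the alkene epoxidised.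
- Comparison: it is stronger on ring-A stereochemistry and comparable in bond count. It is weaker in the mechanism of the bridgehead acylation and in step economy after the key step, where the chosen plan needs two steps (11 and 12) for the same ring-B pattern.

Key step: step 4

Convention: names use the core numbering C1–C9; exo means on the side of the C9 bridge and endo on the side of the other three-carbon bridge; the bridgeheads keep the absolute configuration of 8 throughout.

Assumption: the cupreidine-derived catalyst is taken to give the (S) configuration at C5 of 7; if the sense is the opposite, its cupreine-derived pseudoenantiomer is used under the same conditions.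

## Route

Step 1
Reactants: 1 2-methoxybenzoic acid
Product: 2 tert-butyl 2-methoxybenzoate
Conditions: t-BuOC(=NH)CCl3 (2 equiv), CH2Cl2/cyclohexane, rt
Reagents that add atoms: tert-butyl 2,2,2-trichloroacetimidate, CC(C)(C)OC(=N)C(Cl)(Cl)Cl
Why: tert-Butylation of a carboxylic acid by a trichloroacetimidate, in which the acid itself protonates the imidate. The tert-butyl ester replaces a methyl ester because it resists ammonolysis in the Birch step, enlarges the group that the Michael catalyst reads, and is later removed without hydroxide, which would open the β-dicarbonyl core by retro-Claisen or retro-aldol.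

Step 2
Reactants: 2 tert-butyl 2-methoxybenzoate
Product: 4 tert-butyl 2-methoxycyclohexa-2,5-diene-1-carboxylate, via potassium ester dienolate 3 (not isolated)
Conditions: K (2.2 equiv), NH3(l)/THF, t-BuOH (1 equiv), −78 °C; then NH4Cl
Reagents that add atoms: none
Why: Birch reduction of an o-anisate ester: two electron transfers and protonation para to the ester leave the ester dienolate 3. Kinetic protonation of 3 at the ester α-carbon by NH4Cl gives the 1,4-diene with the enol ether intact.

Step 3
Reactants: 4 tert-butyl 2-methoxycyclohexa-2,5-diene-1-carboxylate
Product: 5 tert-butyl 6-oxocyclohex-2-ene-1-carboxylate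
Conditions: (CO2H)2 (0.2 equiv), THF/H2O, 0 °C → rt, argon; used at once
Reagents that add atoms: water, O
Why: Mild acid hydrolysis of the enol ether (C-protonation, hemiketal, loss of methanol); oxalic acid is too weak to move the remaining alkene into conjugation or to cleave the tert-butyl ester. Compound 5 is kept under argon and used directly because its enol form can aromatise in air.

Step 4
Reactants: 5 tert-butyl 6-oxocyclohex-2-ene-1-carboxylate; 6 acrolein
Product: 8 tert-butyl (1R,2S,5S)-2-hydroxy-9-oxobicyclo[3.3.1]non-6-ene-5-carboxylate, via tert-butyl (1S)-6-oxo-1-(3-oxopropyl)cyclohex-2-ene-1-carboxylate 7 (not isolated)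
Conditions: 9-O-(9-phenanthryl)cupreidine (10 mol%), CH2Cl2, −40 °C, slow addition of 6; then 1,1,3,3-tetramethylguanidine (20 mol%), 0 °C → rt
Reagents that add atoms: none
Why: The quinuclidine nitrogen of the catalyst deprotonates 5 and holds the dienolate as a chiral ammonium ion pair while the 6′-hydroxyl hydrogen-bonds acrolein, so the doubly activated C5 adds to the enal β-carbon on one face and forms the C4–C5 bond; the closest known reaction type is the bifunctional cinchona-catalysed Michael addition of cyclic β-keto esters to enals. The quaternary centre C5 is therefore set by the catalyst, helped by the bulk of the tert-butyl ester. After the guanidine base is added, the C9 ketone of 7 enolises towards C1, its only remaining α-carbon, and C1 attacks the tethered aldehyde to form the C1–C2 bond; ring A closes by a 6-(enolendo)-exo-trig aldol, the enolate C1=C9 lying inside the new ring, as in base-mediated Michael–aldol bicycloannulations to 2-hydroxybicyclo[3.3.1]nonan-9-ones. C1 is fixed by the tether, because the three-carbon chain on C5 can only reach the face of ring B from which it hangs and the new bridge must be diaxial. C2 is not relied upon: hydrogen bonding of the aldehyde oxygen to the enolate oxygen should favour the exo alcohol, and any endo epimer is carried into step 5, where both give 9. The step needs α- and not γ-attack of the cross-conjugated dienolate, which the higher charge density at the carbon between the two carbonyls should secure, and it needs the ketol to persist, which is secured because dehydration would require a C1=C2 bridgehead alkene. Low temperature and slow addition of 6 keep 1,2-addition and acrolein oligomerisation down, and the C6=C7 alkene is a spectator.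

Step 5
Reactants: 8 tert-butyl (1R,2S,5S)-2-hydroxy-9-oxobicyclo[3.3.1]non-6-ene-5-carboxylate
Product: 9 tert-butyl 2,9-dioxobicyclo[3.3.1]non-6-ene-5-carboxylate
Conditions: Dess–Martin periodinane (1.3 equiv), CH2Cl2, 0 °C → rt
Reagents that add atoms: none
Why: Dess–Martin oxidation of a secondary alcohol under non-basic conditions that cannot start a retro-aldol; both C2 epimers converge on one dione. C1 lies between two carbonyls but cannot enolise into a bridgehead double bond, so it keeps its configuration.

Step 6
Reactants: 9 tert-butyl 2,9-dioxobicyclo[3.3.1]non-6-ene-5-carboxylate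
Product: 12 tert-butyl 3-exo-azido-2,9-dioxobicyclo[3.3.1]non-6-ene-5-carboxylate, via potassium C3 enolate 10 (not isolated), via potassium sulfonyltriazenide 11 (not isolated)
Conditions: KN(SiMe3)2 (1.05 equiv), THF, −78 °C; 2,4,6-triisopropylbenzenesulfonyl azide, −78 °C; AcOH, −78 °C → rt
Reagents that add atoms: 2,4,6-triisopropylbenzenesulfonyl azide, CC(C)c1cc(C(C)C)c(S(=O)(=O)N=[N+]=[N-])c(C(C)C)c1
Why: Electrophilic azide transfer to a ketone enolate with a sulfonyl azide: the hindered amide base removes a proton from C3, the only α-carbon that can give a planar enolate, the enolate adds to the terminal azide nitrogen on the exo face away from ring B, and acetic acid collapses the triazenide to the azide. The exo azide is equatorial on ring A and is also the thermodynamic epimer, since an endo group at C3 would point at C7.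

Step 7
Reactants: 12 tert-butyl 3-exo-azido-2,9-dioxobicyclo[3.3.1]non-6-ene-5-carboxylate
Product: 13 tert-butyl 3-exo-azido-2-endo-hydroxy-9-oxobicyclo[3.3.1]non-6-ene-5-carboxylate
Conditions: LiAlH(Ot-Bu)3 (1.1 equiv), THF, −78 °C; aq. potassium sodium tartrate
Reagents that add atoms: none
Why: Hydride reduction of an α-azido ketone: C2 is activated by the azide and open, whereas C9 sits between a quaternary and a tertiary carbon, so one equivalent of a bulky hydride should stop at C2. Attack is expected on the exo face, anti to the axial C1–C8 bond (Felkin-type, torsionally staggered), so the new hydroxyl is endo (equatorial) and trans to the azide. Chelation to the azide cannot turn the hydride to the endo face of this rigid bicycle, so the configuration is corrected in step 8.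

Step 8
Reactants: 13 tert-butyl 3-exo-azido-2-endo-hydroxy-9-oxobicyclo[3.3.1]non-6-ene-5-carboxylate
Product: 16 tert-butyl 3-exo-azido-2-exo-hydroxy-9-oxobicyclo[3.3.1]non-6-ene-5-carboxylate, via C2-endo triflate 14 (not isolated), via C2-exo nitrite ester 15 (not isolated)
Conditions: Tf2O (1.3 equiv), pyridine, CH2Cl2, −20 °C; then Bu4NNO2 (4 equiv), MeCN, 0 °C → rt; aqueous work-up
Reagents that add atoms: tetrabutylammonium nitrite, CCCC[N+](CCCC)(CCCC)CCCC.[O-]N=O
Why: Lattrell–Dax inversion: nitrite oxygen displaces the equatorial triflate by SN2 from the exo face and the alkyl nitrite hydrolyses on work-up, giving the axial exo alcohol cis to the azide. E2 is disfavoured because no C–H bond is antiperiplanar to the equatorial C2–O bond and C1 cannot become a bridgehead alkene carbon.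

Step 9
Reactants: 16 tert-butyl 3-exo-azido-2-exo-hydroxy-9-oxobicyclo[3.3.1]non-6-ene-5-carboxylate
Product: 18 3-exo-azido-9-oxo-2-exo-(triethylsilyloxy)bicyclo[3.3.1]non-6-ene-5-carboxylic acid, via bis(triethylsilyl) ether ester 17 (not isolated)
Conditions: Et3SiOTf (3 equiv), 2,6-lutidine, CH2Cl2, 0 °C → rt; then THF/H2O, rt
Reagents that add atoms: triethylsilyl trifluoromethanesulfonate, CC[Si](CC)(CC)OS(=O)(=O)C(F)(F)F
Why: Silyl triflate with 2,6-lutidine silylates the C2 hydroxyl and converts the tert-butyl ester into a silyl ester with loss of isobutene (silyl-triflate cleavage of tert-butyl esters); water then hydrolyses only the labile silyl ester. No alkoxide or hydroxide is present, so neither retro-aldol at C2 nor retro-Claisen at C9 can start, and the bridgehead β-keto acid cannot decarboxylate through an anti-Bredt enol.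

Step 10
Reactants: 18 3-exo-azido-9-oxo-2-exo-(triethylsilyloxy)bicyclo[3.3.1]non-6-ene-5-carboxylic acid
Product: 22 3-exo-azido-5-hydroxy-2-exo-(triethylsilyloxy)bicyclo[3.3.1]non-6-en-9-one, via acid chloride 19 (not isolated), via O-acyl thiohydroxamate 20 (not isolated), via C5 hydroperoxide 21 (not isolated)
Conditions: Me2C=C(Cl)NMe2, CH2Cl2, 0 °C; sodium 2-thioxopyridin-1(2H)-olate (NaC5H4NOS), DMAP (cat.), dark; t-BuSH, O2, hν (visible), toluene, 0 °C; then Me2S, rt
Reagents that add atoms: dioxygen, O=O
Why: Barton decarboxylative oxygenation: the acid is activated under neutral conditions and converted into its O-acyl thiohydroxamate, visible light starts a chain in which the acyloxy radical loses CO2, the bridgehead C5 radical is trapped by O2 and the peroxyl radical takes hydrogen from the thiol; Me2S reduces the hydroperoxide. The C5 radical is a σ radical orthogonal to both the C6=C7 π bond and the C9 carbonyl, so it cannot transpose, and a bridgehead can only take up oxygen with retention.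

Step 11
Reactants: 22 3-exo-azido-5-hydroxy-2-exo-(triethylsilyloxy)bicyclo[3.3.1]non-6-en-9-one
Product: 24 3-exo-azido-2-exo,5,8-exo-trihydroxybicyclo[3.3.1]non-6-en-9-one, via 5,8-diol C2 triethylsilyl ether 23 (not isolated)
Conditions: SeO2 (1.5 equiv), 1,4-dioxane, 80 °C; filter; then AcOH/THF/H2O (3:1:1), rt
Reagents that add atoms: selenium dioxide, O=[Se]=O
Why: Allylic oxidation by SeO2 (ene reaction, then [2,3]-sigmatropic shift): C8 holds the only allylic hydrogens, selenium bonds to C6 on the open exo face while the axial exo C8–H is removed, and the [2,3] shift returns oxygen to C8 on the same face with the alkene back at C6=C7, giving the exo alcohol. No ketone in 22 has an enolisable α-hydrogen, so α-oxidation of a carbonyl cannot compete; aqueous acetic acid then removes the silyl group before any epoxide is present.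

Step 12
Reactants: 24 3-exo-azido-2-exo,5,8-exo-trihydroxybicyclo[3.3.1]non-6-en-9-one
Product: 25 3-exo-azido-6,7-exo-epoxy-2-exo,5,8-exo-trihydroxybicyclo[3.3.1]nonan-9-one
Conditions: VO(acac)2 (5 mol%), t-BuOOH (1.5 equiv), CH2Cl2, 0 °C → rt
Reagents that add atoms: tert-butyl hydroperoxide, CC(C)(C)OO
Why: Hydroxyl-directed epoxidation: the pseudo-axial C8 hydroxyl binds vanadium and delivers the peroxide oxygen to the alkene face it occupies, which is also the sterically open exo face, so the epoxide forms syn to the C8 hydroxyl. The bridgehead C5 hydroxyl lies in the nodal plane of the alkene and cannot direct to the endo face.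

Step 13
Reactants: 26 pentylmagnesium bromide; 27 hex-5-enenitrile
Product: 29 undec-1-en-6-one, via N-bromomagnesium ketimine 28 (not isolated)
Conditions: Et2O, 0 °C → reflux; then 2 M HCl, 0 °C → rt
Reagents that add atoms: water, O
Why: Grignard addition to a nitrile stops at the magnesium ketimine, which cannot accept a second equivalent; aqueous acid hydrolyses it to the ketone.

Step 14
Reactants: 29 undec-1-en-6-one; 30 acrylic acid
Product: 31 (E)-7-oxododec-2-enoic acid
Conditions: second-generation Hoveyda–Grubbs catalyst RuCl2(H2IMes)(=CH-C6H4-2-O-i-Pr) (3 mol%), 30 (3 equiv), CH2Cl2, 40 °C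
Reagents that add atoms: none
Why: Olefin cross-metathesis of a terminal alkene with an electron-poor partner: acrylic acid does not homodimerise readily, so the cross product should dominate and form as the favoured E isomer. The ketone is inert to the ruthenium carbene.

Step 15
Reactants: 25 3-exo-azido-6,7-exo-epoxy-2-exo,5,8-exo-trihydroxybicyclo[3.3.1]nonan-9-one; 31 (E)-7-oxododec-2-enoic acid
Product: 34 target, via iminophosphorane 32 (not isolated), via amino triol 33 (not isolated)
Conditions: PMe3 (1.5 equiv), THF/H2O, rt; concentrate; then 31 (1.1 equiv), 4-(4,6-dimethoxy-1,3,5-triazin-2-yl)-4-methylmorpholinium chloride (DMTMM), THF/MeOH, 0 °C → rt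
Reagents that add atoms: none
Why: Staudinger reduction converts the azide into the amine without touching the epoxide, the ketone or the hydroxyls. The amine is then acylated by the acyloxytriazine formed from 31 and DMTMM, which needs no added base and leaves the three hydroxyls alone, so the target never meets alkoxide.

## Compound list

1 | 2-methoxybenzoic acid | COc1ccccc1C(=O)O | starting material
2 | tert-butyl 2-methoxybenzoate | COc1ccccc1C(=O)OC(C)(C)C | intermediate
3 | potassium dienolate of tert-butyl 2-methoxycyclohexa-2,5-diene-1-carboxylate | [K+].COC1=CCC=CC1=C([O-])OC(C)(C)C | intermediate (not isolated)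
4 | tert-butyl 2-methoxycyclohexa-2,5-diene-1-carboxylate (racemic) | COC1=CCC=CC1C(=O)OC(C)(C)C | intermediate
5 | tert-butyl 6-oxocyclohex-2-ene-1-carboxylate (racemic, enolisable) | CC(C)(C)OC(=O)C1C=CCCC1=O | intermediate
6 | acrolein | C=CC=O | starting material
7 | tert-butyl (1S)-6-oxo-1-(3-oxopropyl)cyclohex-2-ene-1-carboxylate | O=CCC[C@@]1(C(=O)OC(C)(C)C)C(=O)CCC=C1 | intermediate (not isolated)
8 | tert-butyl (1R,2S,5S)-2-hydroxy-9-oxobicyclo[3.3.1]non-6-ene-5-carboxylate (core numbering; 2-exo hydroxyl; any 2-endo epimer is carried along) | C1C[C@@]2(C(=O)OC(C)(C)C)C(=O)[C@H](CC=C2)[C@H]1O | intermediate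
9 | tert-butyl 2,9-dioxobicyclo[3.3.1]non-6-ene-5-carboxylate | C1C[C@@]2(C(=O)OC(C)(C)C)C(=O)[C@H](CC=C2)C1=O | intermediate
10 | potassium C2–C3 enolate of 9 | [K+].C=1C[C@@]2(C(=O)OC(C)(C)C)C(=O)[C@H](CC=C2)C=1[O-] | intermediate (not isolated)
11 | potassium 3-(3-exo-core)-1-(2,4,6-triisopropylbenzenesulfonyl)triazenide of the dione | [K+].CC(C)c1cc(C(C)C)c(S(=O)(=O)[N-]N=N[C@H]2C[C@@]3(C(=O)OC(C)(C)C)C(=O)[C@H](CC=C3)C2=O)c(C(C)C)c1 | intermediate (not isolated)
12 | tert-butyl 3-exo-azido-2,9-dioxobicyclo[3.3.1]non-6-ene-5-carboxylate | [N-]=[N+]=N[C@H]1C[C@@]2(C(=O)OC(C)(C)C)C(=O)[C@H](CC=C2)C1=O | intermediate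
13 | tert-butyl 3-exo-azido-2-endo-hydroxy-9-oxobicyclo[3.3.1]non-6-ene-5-carboxylate | [N-]=[N+]=N[C@H]1C[C@@]2(C(=O)OC(C)(C)C)C(=O)[C@H](CC=C2)[C@@H]1O | intermediate
14 | tert-butyl 3-exo-azido-9-oxo-2-endo-(trifluoromethanesulfonyloxy)bicyclo[3.3.1]non-6-ene-5-carboxylate | [N-]=[N+]=N[C@H]1C[C@@]2(C(=O)OC(C)(C)C)C(=O)[C@H](CC=C2)[C@@H]1OS(=O)(=O)C(F)(F)F | intermediate (not isolated)
15 | tert-butyl 3-exo-azido-2-exo-(nitrosooxy)-9-oxobicyclo[3.3.1]non-6-ene-5-carboxylate | [N-]=[N+]=N[C@H]1C[C@@]2(C(=O)OC(C)(C)C)C(=O)[C@H](CC=C2)[C@H]1ON=O | intermediate (not isolated)
16 | tert-butyl 3-exo-azido-2-exo-hydroxy-9-oxobicyclo[3.3.1]non-6-ene-5-carboxylate | [N-]=[N+]=N[C@H]1C[C@@]2(C(=O)OC(C)(C)C)C(=O)[C@H](CC=C2)[C@H]1O | intermediate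
17 | triethylsilyl 3-exo-azido-9-oxo-2-exo-(triethylsilyloxy)bicyclo[3.3.1]non-6-ene-5-carboxylate | [N-]=[N+]=N[C@H]1C[C@@]2(C(=O)O[Si](CC)(CC)CC)C(=O)[C@H](CC=C2)[C@H]1O[Si](CC)(CC)CC | intermediate (not isolated)
18 | 3-exo-azido-9-oxo-2-exo-(triethylsilyloxy)bicyclo[3.3.1]non-6-ene-5-carboxylic acid | [N-]=[N+]=N[C@H]1C[C@@]2(C(=O)O)C(=O)[C@H](CC=C2)[C@H]1O[Si](CC)(CC)CC | intermediate
19 | 3-exo-azido-9-oxo-2-exo-(triethylsilyloxy)bicyclo[3.3.1]non-6-ene-5-carbonyl chloride | [N-]=[N+]=N[C@H]1C[C@@]2(C(=O)Cl)C(=O)[C@H](CC=C2)[C@H]1O[Si](CC)(CC)CC | intermediate (not isolated)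
20 | 2-thioxopyridin-1(2H)-yl 3-exo-azido-9-oxo-2-exo-(triethylsilyloxy)bicyclo[3.3.1]non-6-ene-5-carboxylate | [N-]=[N+]=N[C@H]1C[C@@]2(C(=O)On3ccccc3=S)C(=O)[C@H](CC=C2)[C@H]1O[Si](CC)(CC)CC | intermediate (not isolated)
21 | 3-exo-azido-5-hydroperoxy-2-exo-(triethylsilyloxy)bicyclo[3.3.1]non-6-en-9-one | [N-]=[N+]=N[C@H]1C[C@@]2(OO)C(=O)[C@H](CC=C2)[C@H]1O[Si](CC)(CC)CC | intermediate (not isolated)
22 | 3-exo-azido-5-hydroxy-2-exo-(triethylsilyloxy)bicyclo[3.3.1]non-6-en-9-one | [N-]=[N+]=N[C@H]1C[C@@]2(O)C(=O)[C@H](CC=C2)[C@H]1O[Si](CC)(CC)CC | intermediate
23 | 3-exo-azido-5,8-exo-dihydroxy-2-exo-(triethylsilyloxy)bicyclo[3.3.1]non-6-en-9-one | [N-]=[N+]=N[C@H]1C[C@@]2(O)C(=O)[C@H]([C@H](O)C=C2)[C@H]1O[Si](CC)(CC)CC | intermediate (not isolated)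
24 | 3-exo-azido-2-exo,5,8-exo-trihydroxybicyclo[3.3.1]non-6-en-9-one | [N-]=[N+]=N[C@H]1C[C@@]2(O)C(=O)[C@H]([C@H](O)C=C2)[C@H]1O | intermediate
25 | 3-exo-azido-6,7-exo-epoxy-2-exo,5,8-exo-trihydroxybicyclo[3.3.1]nonan-9-one | [N-]=[N+]=N[C@H]1C[C@@]2(O)C(=O)[C@H]([C@H](O)[C@@H]3O[C@@H]32)[C@H]1O | intermediate
26 | pentylmagnesium bromide | CCCCC[Mg]Br | starting material
27 | hex-5-enenitrile | C=CCCCC#N | starting material
28 | N-(bromomagnesio)undec-1-en-6-imine | CCCCCC(=N[Mg]Br)CCCC=C | intermediate (not isolated)
29 | undec-1-en-6-one | CCCCCC(=O)CCCC=C | intermediate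
30 | acrylic acid | C=CC(=O)O | starting material
31 | (E)-7-oxododec-2-enoic acid | CCCCCC(=O)CCC/C=C/C(=O)O | intermediate
32 | 6,7-exo-epoxy-2-exo,5,8-exo-trihydroxy-3-exo-[(trimethyl-λ5-phosphanylidene)amino]bicyclo[3.3.1]nonan-9-one | CP(C)(C)=N[C@H]1C[C@@]2(O)C(=O)[C@H]([C@H](O)[C@@H]3O[C@@H]32)[C@H]1O | intermediate (not isolated)
33 | 3-exo-amino-6,7-exo-epoxy-2-exo,5,8-exo-trihydroxybicyclo[3.3.1]nonan-9-one | N[C@H]1C[C@@]2(O)C(=O)[C@H]([C@H](O)[C@@H]3O[C@@H]32)[C@H]1O | intermediate (not isolated)
34 | (E)-N-(6,7-exo-epoxy-2-exo,5,8-exo-trihydroxy-9-oxobicyclo[3.3.1]nonan-3-exo-yl)-7-oxododec-2-enamide | CCCCCC(=O)CCC/C=C/C(=O)N[C@H]1C[C@@]2(O)C(=O)[C@H]([C@H](O)[C@@H]3O[C@@H]32)[C@H]1O | target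

## Step count and least certain steps

Total: 15 steps. Longest linear sequence: 13 steps (steps 1 to 12 and 15, from 2-methoxybenzoic acid); steps 13 and 14 make the side chain.

**Step 4 (key step).** The most likely failure is erosion of enantioselectivity, together with γ-alkylation or aromatisation of the donor. The cross-conjugated dienolate of 5 is more reactive and less tightly organised than a saturated β-keto ester enolate, so uncatalysed background addition can compete. The fallback replaces catalyst control by a covalently bound auxiliary. It sets out from 5, which is condensed with (R)-1-phenylethylamine (this antipode is chosen to give the (S) centre) to the enamino ester tert-butyl 2-{[(1R)-1-phenylethyl]amino}cyclohexa-1,5-diene-1-carboxylate F1. Addition of F1 to 6 in THF on the face away from the phenyl group gives the imine adduct tert-butyl (1S)-1-(3-oxopropyl)-6-{[(1R)-1-phenylethyl]imino}cyclohex-2-ene-1-carboxylate F2. Aqueous acetic acid hydrolyses F2 and the fallback comes back at 7, which is then closed to 8 with the same guanidine base.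

**Step 6.** The most likely failure is diazo transfer or loss of dinitrogen in place of clean azide transfer. Ketone-derived triazenides fragment less cleanly than imide-derived ones and the α-azido ketone is base-labile; competing deprotonation at the bridgehead C1 is a lesser risk. The fallback changes from an anionic to a radical azidation. It sets out from 9, which is silylated (i-Pr3SiOTf, Et3N) to tert-butyl 9-oxo-2-(triisopropylsilyloxy)bicyclo[3.3.1]nona-2,6-diene-5-carboxylate F3. Treatment of F3 with (NH4)2Ce(NO3)6 and NaN3 in MeCN at −20 °C adds an azidyl radical to C3 on the exo face, oxidises the adduct and expels silicon. The fallback comes back at 12.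

**Step 8.** The most likely failure is slow displacement with competing fragmentation or attack through nitrite nitrogen. The C2–O bond is antiperiplanar to C1–C9, so any nucleophile that adds to the C9 carbonyl can cleave that bond, and the adjacent azide retards SN2. Should step 7 deliver some exo alcohol directly, that material joins the route at 16. The fallback avoids a discrete β-keto triflate by a one-flask redox condensation. It sets out from 13, which is treated with the preformed PPh3/diisopropyl azodicarboxylate betaine (formed at 0 °C so that it outruns the Staudinger reaction) and 4-nitrobenzoic acid in toluene. This gives tert-butyl 3-exo-azido-2-exo-(4-nitrobenzoyloxy)-9-oxobicyclo[3.3.1]non-6-ene-5-carboxylate F4 by Mitsunobu inversion. The ester is removed with NaN3 in MeOH at 40 °C, a near-neutral methanolysis, and the fallback comes back at 16.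

**Step 10.** The most likely failure is consumption of the C6=C7 alkene by thiyl radical addition under oxygen, or a short chain. The bridgehead radical next to a carbonyl forms more slowly than an ordinary tertiary radical, which gives thiol chemistry time to compete. The fallback removes both the thiol and the acylating agent. It sets out from 18, whose carboxylate is oxidised directly by photoexcited 9-mesityl-10-methylacridinium tetrafluoroborate (5 mol%) with 2,6-lutidine under O2 and blue light in MeCN. Loss of CO2 and trapping by oxygen give the hydroperoxide 21, and Me2S then brings the fallback back at 22. No new compound is involved.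

**Step 11.** The most likely failure is a sluggish ene reaction with over-oxidation at C8 or acid-induced acyloin shift of the C5 ketol on forcing. The alkene is cis-disubstituted, flanked by the quaternary C5 and electron-poor. The fallback changes from a pericyclic to a radical–copper allylic oxidation. It sets out from 22, which is treated with CuBr (5 mol%) and tert-butyl perbenzoate in MeCN/benzene at 60 °C. Hydrogen abstraction at C8 and capture of the allyl radical by the copper benzoate at the less hindered terminus on the exo face give 3-exo-azido-8-exo-benzoyloxy-5-hydroxy-2-exo-(triethylsilyloxy)bicyclo[3.3.1]non-6-en-9-one F5. Methanolysis with catalytic K2CO3 in MeOH at 0 °C, kept short because of the retro-aldol risk, brings the fallback back at 23, which is desilylated as in step 11.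

## Further compounds

F1 | step 4 | tert-butyl 2-{[(1R)-1-phenylethyl]amino}cyclohexa-1,5-diene-1-carboxylate | CC(C)(C)OC(=O)C1=C(N[C@H](C)c2ccccc2)CCC=C1
F2 | step 4 | tert-butyl (1S)-1-(3-oxopropyl)-6-{[(1R)-1-phenylethyl]imino}cyclohex-2-ene-1-carboxylate | CC(C)(C)OC(=O)[C@@]1(CCC=O)C=CCCC1=N[C@H](C)c2ccccc2
F3 | step 6 | tert-butyl 9-oxo-2-(triisopropylsilyloxy)bicyclo[3.3.1]nona-2,6-diene-5-carboxylate | C=1C[C@@]2(C(=O)OC(C)(C)C)C(=O)[C@H](CC=C2)C=1O[Si](C(C)C)(C(C)C)C(C)C
F4 | step 8 | tert-butyl 3-exo-azido-2-exo-(4-nitrobenzoyloxy)-9-oxobicyclo[3.3.1]non-6-ene-5-carboxylate | [N-]=[N+]=N[C@H]1C[C@@]2(C(=O)OC(C)(C)C)C(=O)[C@H](CC=C2)[C@H]1OC(=O)c3ccc(cc3)[N+](=O)[O-]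
F0 | step 10 | none | none
F5 | step 11 | 3-exo-azido-8-exo-benzoyloxy-5-hydroxy-2-exo-(triethylsilyloxy)bicyclo[3.3.1]non-6-en-9-one | [N-]=[N+]=N[C@H]1C[C@@]2(O)C(=O)[C@H]([C@H](OC(=O)c3ccccc3)C=C2)[C@H]1O[Si](CC)(CC)CC
A1 | alternative 1 | C2-exo carbamate of the protected epoxy core (C5 triethylsilyl ether, C8 tert-butyldimethylsilyl ether) | C1C[C@@]2(O[Si](CC)(CC)CC)C(=O)[C@H]([C@H](O[Si](C)(C)C(C)(C)C)[C@@H]3O[C@@H]32)[C@H]1OC(N)=O
A2 | alternative 1 | C2,C3 cis-fused oxazolidinone of the protected epoxy core | O=C1N[C@H]2C[C@@]3(O[Si](CC)(CC)CC)C(=O)[C@H]([C@H](O[Si](C)(C)C(C)(C)C)[C@@H]4O[C@@H]43)[C@H]2O1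
A3 | alternative 2 | (2Z,5Z)-4-acetyl-4-hydroxyhepta-2,5-dienedial | CC(=O)C(O)(/C=C\C=O)/C=C\C=O
A4 | alternative 2 | meso 2-exo,5,8-exo-trihydroxybicyclo[3.3.1]nona-3,6-dien-9-one | O[C@@]12C=C[C@H](O)[C@@H]([C@H](O)C=C1)C2=O
A5 | alternative 3 | trimethylsilyl enol ether (C9=C1) of the ring-A ketone with C2 and C5 tert-butyldimethylsilyl ethers and C3 dibenzylamine | c1ccccc1CN(Cc2ccccc2)[C@H]3CC(O[Si](C)(C)C(C)(C)C)C(O[Si](C)(C)C)=C[C@H]3O[Si](C)(C)C(C)(C)C
A6 | alternative 3 | malonyl dichloride | ClC(=O)CC(Cl)=O
A7 | alternative 3 | 3-exo-(dibenzylamino)-2-exo,5-bis(tert-butyldimethylsilyloxy)bicyclo[3.3.1]nonane-6,8,9-trione | c3ccccc3CN(Cc4ccccc4)[C@H]1C[C@@]2(O[Si](C)(C)C(C)(C)C)C(=O)[C@H](C(=O)CC2=O)[C@H]1O[Si](C)(C)C(C)(C)C
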